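## The problem

The target is a furofuranone lignan. A γ-lactone, ring A (C1–O2–C3(=O)–C4–C5), is cis-fused along C4–C5 to a tetrahydrofuran, ring B (C4–C5–C6–O7–C8); C1 carries the 4-hydroxy-3,5-dimethoxyphenyl group and C8 the 3,4-dihydroxyphenyl group. There are four contiguous stereocentres, C1 (S), C4 (R), C5 (S) and C8 (S). All four hydrogens lie on the convex face, so both aryl groups point into the concave face; this is the least stable arrangement and must be made under kinetic control and then left alone. The cis ring fusion is enforced by strain, so C4 can be set last by protonation. C1 and C5 are vicinal and can both come from one trans epoxide opened with inversion at C5, which puts the C1 aryl group cis to C6; C8 is separated from that pair by C4 and needs its own control element. Both benzylic C–O bonds (C1–O2 and C8–O7) stand para to a phenol in the target and would ionise in acid and re-close to the exo isomers. C8–O7 is also β to the lactone carbonyl and open to base-induced elimination, and the catechol oxidises easily, so the phenols must stay masked until a last neutral step. The enabling feature is the position of C4 between the C3 carbonyl and the benzylic carbon C8: with one extra carboxyl group it is the α-carbon of an arylidene malonate (C8=C4), while O7–C6–C5–C1–O2 is the oxygen pattern of an epoxidised cinnamyl alcohol. An alkoxide at O7 that adds to C8 creates a carbanion at C4 placed for a five-membered closure onto epoxide carbon C5, and the oxygen freed at C1 is one five-membered ring away from a C4 ester.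

## Retrosynthesis

**Debenzylation (14 from 13).** Only the three O–benzyl bonds are cut. Freeing the phenols earlier would carry p-hydroxybenzylic C–O bonds through heat or base. Benzyl is preferred to silyl or acetal groups because it survives alkoxide and zerovalent palladium and leaves under neutral hydrogenolysis. The forward step must cleave aryl benzyl ethers faster than the two ring benzylic C–O bonds.

**Carboxyl at C4 (13 from 11 through 12).** A carboxyl group is added back on C4 as an allyl ester, which makes C4 a malonate carbon. A benzyl ester would release the acid only together with the free phenols, so the decarboxylation would have to be run hot on the acid-labile polyphenol. The allyl ester is removed with zerovalent palladium and formate while the phenols are still benzylated, and the half-acid 12 then loses CO2. The forward reaction only has to give the cis fusion at C4, which strain guarantees.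

**Cascade (11 from 5 and 8).** Three bonds are cut at once: O7–C8, C4–C5 and O2–C3. Cutting only C4–C5 and O2–C3 (an untethered malonate opening of the aryl epoxide) would send the nucleophile to benzylic C1; tying the malonate to O7 first makes attack at C5 a five-membered exo closure. Cutting only O7–C8 would require ring A, with its cis substituents, from a separate multi-step sequence. The precursors are far simpler: 5 holds two stereocentres from a reagent-controlled epoxidation and 8 is achiral. The step must deliver reversible alkoxide addition, C5-selective opening with inversion, and faster closure of the C8 epimer that gives the 2,4-cis tetrahydrofuran.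

**Arylidene malonate (8 from 6 and 7).** The C8=C4 bond is cut by a Knoevenagel disconnection to aldehyde 6 and diallyl malonate 7. The two ester groups are identical, so the condensation has no selectivity issue. Allyl esters also make the alkoxide released in the lactonisation identical with the ester alkoxy group, so transesterification by it is degenerate.

**Epoxy alcohol (5 from 4, 3, 1 and 2).** Removing the epoxide oxygen gives (E)-allylic alcohol 4, the best substrate class for the Sharpless asymmetric epoxidation (Ti(OiPr)4, tartrate ester), which fixes C1 and C5 in absolute terms. Routes through a cinnamate epoxidation or a dihydroxylation would add steps. 4 goes back to ester 3 by hydride reduction, and 3 to aldehyde 1 and phosphonate 2 by a Horner–Wadsworth–Emmons cut that secures the (E) geometry.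

## Roads not taken

Alternative 1: ring B is cut at C6–O7 and traced to a cyclopropane. In keto ester A1 the cyclopropane (C4, C5, C6) carries the ester and the catechol-derived aroyl group on C4 (C8 as ketone) and the syringyl-derived aroyl group on C5 (C1 as ketone). Under iodide catalysis, iodide opens C4–C6 at C6 and the enolate oxygen displaces it, giving dihydrofuran A2 (Cloke–Wilson ring expansion).
- Merits: the key step belongs to a known reaction class, which the chosen cascade does not, and A2 holds every skeletal atom. Hydrogenation of C4=C8 from the face away from the C5 substituent would in principle give the all-cis array.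
- Weak points: C4, C8 and C1 are still to be set by two separate reductions. The tetrasubstituted donor–acceptor C4=C8 bond hydrogenates slowly and competes with O-benzyl hydrogenolysis. The C5 hydrogen of A2 is α to an aryl ketone and allylic, so epimerisation and aromatisation to the furan threaten. The reduction at C1 has no clear bias towards the aryl group cis to C6, and A1 needs an enantioselective cyclopropanation.
- Comparison: the chosen plan is less precedented in its key step, but it takes C1 and C5 from one epoxide and needs no later step that creates C1, C5 or C8.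

Alternative 2: ring A is cut at C1–C5 and C3–C4 to a four-membered ketone, with O2 inserted afterwards. The arylketene from acid chloride A3 and an amine base would add to 2,5-dihydrofuran A4 to give cyclobutanone A5, and Baeyer–Villiger oxidation would lead to lactone A6.
- Merits: this is the shortest entry to the bicyclic core. The endo preference of ketene cycloadditions, followed by oxygen insertion with retention, delivers the contra-thermodynamic C1 aryl group (cis to C6) more reliably than any other road, the chosen one included.
- Weak points: A5 is racemic and no simple reagent control exists for this cycloaddition. Monoarylketenes dimerise readily and unactivated A4 is a poor partner. Both α-carbons of A5 are secondary, so the site of oxygen insertion is not secure. Above all, A6 lacks the catechol ring: C8 is a methylene group, and arylating one of two ether α-positions with endo selectivity has no dependable solution.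
- Comparison: the chosen plan brings the C8 aryl group in with the malonate and takes its absolute configuration from the epoxidation.

Alternative 3: ring B is cut at O7–C8 and closed last by reduction. Keto lactone A7 (ring A complete, an aroyl group on C4, a free hydroxymethyl group on C5) would form the cyclic hemiketal and then the oxocarbenium ion with acid. A silane would deliver hydride to C8 from the convex face while C4 settles into the cis fusion; the product A8 is identical with 13.
- Merits: control of C8 by convex-face attack is better founded than the kinetic selection on which the chosen cascade relies.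
- Weak points: the difficulty moves to A7. Its ring A needs the C1 aryl group cis to C6, which calls either for the same epoxide opening (where an untethered carbon nucleophile attacks benzylic C1, not C5) or for a longer aldol sequence, and acylation at C4 adds steps. Under acid the C6 hydroxyl and the C1 acyloxy group can exchange by translactonisation, which opens a path to an isomeric hemiketal through the C1 oxygen. The ionising, hydride-donating medium also threatens the benzylic C1–O2 bond.
- Comparison: against the better C8 argument the chosen plan sets a much shorter access to the same compound 13, from two fragments with both rings formed in one flask.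

Key step: step 5

Assumption: aldehydes 1 and 6 are used as purchased O-benzyl ethers (both are catalogue compounds), so benzyl is the only phenol protecting group in the route.

## Route

Step 1
Reactants: 1 4-(benzyloxy)-3,5-dimethoxybenzaldehyde; 2 triethyl phosphonoacetate
Product: 3 ethyl (E)-3-[4-(benzyloxy)-3,5-dimethoxyphenyl]prop-2-enoate
Conditions: NaH, THF, 0 °C to rt
Reagents that add atoms: none
Why: Horner–Wadsworth–Emmons olefination; the stabilised phosphonate anion gives the (E)-cinnamate, the geometry the later epoxidation requires.

Step 2
Reactants: 3 ethyl (E)-3-[4-(benzyloxy)-3,5-dimethoxyphenyl]prop-2-enoate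
Product: 4 (E)-3-[4-(benzyloxy)-3,5-dimethoxyphenyl]prop-2-en-1-ol
Conditions: iBu2AlH (2.5 equiv), CH2Cl2, −78 °C; aq. KNaC4H4O6 (potassium sodium tartrate) work-up
Reagents that add atoms: none
Why: 1,2-reduction of a conjugated ester by iBu2AlH to the allylic alcohol; the alkene and the benzyl ether are not touched.

Step 3
Reactants: 4 (E)-3-[4-(benzyloxy)-3,5-dimethoxyphenyl]prop-2-en-1-ol
Product: 5 [(2R,3R)-3-[4-(benzyloxy)-3,5-dimethoxyphenyl]oxiran-2-yl]methanol
Conditions: Ti(OiPr)4 (10 mol %), D-(−)-diethyl tartrate (12 mol %), tBuOOH, 4 Å molecular sieves, CH2Cl2, −20 °C; cold aq. NaOH/NaCl work-up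
Reagents that add atoms: tert-butyl hydroperoxide, CC(C)(C)OO
Why: Sharpless asymmetric epoxidation of an (E)-allylic alcohol; with the D-(−)-tartrate ester the catalyst delivers oxygen to the face that gives the (2R,3R)-epoxide, which sets the later C1 and C5. The 4-benzyloxy group is twisted out of conjugation by its two methoxy neighbours, so the benzylic epoxide should survive the catalytic, sieve-dried conditions.

Step 4
Reactants: 6 3,4-bis(benzyloxy)benzaldehyde; 7 diallyl malonate
Product: 8 diallyl 2-[3,4-bis(benzyloxy)benzylidene]malonate
Conditions: piperidine (10 mol %), AcOH (10 mol %), toluene, reflux, Dean–Stark trap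
Reagents that add atoms: none
Why: Knoevenagel condensation driven by azeotropic removal of water; the two ester groups are identical, so no alkene geometry issue arises.

Step 5
Reactants: 5 [(2R,3R)-3-[4-(benzyloxy)-3,5-dimethoxyphenyl]oxiran-2-yl]methanol; 8 diallyl 2-[3,4-bis(benzyloxy)benzylidene]malonate
Product: 11 allyl (1R,4S,5S,8R)-8-[3,4-bis(benzyloxy)phenyl]-4-[4-(benzyloxy)-3,5-dimethoxyphenyl]-2-oxo-3,7-dioxabicyclo[3.3.0]octane-1-carboxylate, via oxa-Michael adduct 9 (not isolated), via tetrahydrofuran hydroxy diester 10 (not isolated)
Conditions: KOtBu (0.2 equiv), 8 (1.2 equiv), THF, 0 °C to rt (40 °C if closure lags); AcOH quench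
Reagents that add atoms: none
Why: Proposed new method: the alkoxide of 5 (K+ counter-ion) adds reversibly to the β-carbon C8 of 8 (oxa-Michael, O7–C8), which places the charge on malonate carbon C4; this carbanion opens the tethered epoxide at C5 by 5-exo-tet attack anti to the C5–O bond (C4–C5, ring B), and the alkoxide freed at C1 closes ring A by 5-exo-trig acyl substitution on the cis allyl ester (O2–C3), releasing allyl oxide that carries the chain, so base is needed only in catalytic amount. The closest known reaction types are Michael-initiated ring closures in which an alkoxide bearing an internal electrophile adds to an alkylidene malonate, and the opening of epoxides by malonate anions with lactonisation to α-carboxy γ-lactones; neither has been run with an epoxy alcohol as the bifunctional partner. C1 keeps the configuration of the epoxide and C5 is inverted, so the trans epoxide translates into the cis relation of the C1 aryl group and C6; C4 is not a stereocentre until lactonisation, which can only engage the ester cis to C1 because a trans-fused bicycle is out of reach. C8 is the one centre under kinetic control: since the first step is reversible, both C8 epimers of 9 interconvert, and the epimer that can hold the C8 aryl group anti to the forming bond (allylic strain against the planar malonate anion) with the epoxide carbon C1 pseudo-equatorial should close faster, giving the 2,4-cis tetrahydrofuran 10. The second selectivity needed is attack at C5 and not at benzylic C1; the five-membered exo mode, the absence of any Lewis acid and the weakly donating, twisted 4-benzyloxy group all favour C5. The retro-Michael cleavage that usually plagues β-alkoxy enolates is here only the reverse of the first step, and because the base rests as the malonate anion the standing concentration of free epoxy alkoxide is low, which should hold back Payne rearrangement.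

Step 6
Reactants: 11 allyl (1R,4S,5S,8R)-8-[3,4-bis(benzyloxy)phenyl]-4-[4-(benzyloxy)-3,5-dimethoxyphenyl]-2-oxo-3,7-dioxabicyclo[3.3.0]octane-1-carboxylate
Product: 13 (1R,4S,5S,8S)-8-[3,4-bis(benzyloxy)phenyl]-4-[4-(benzyloxy)-3,5-dimethoxyphenyl]-3,7-dioxabicyclo[3.3.0]octan-2-one, via carboxy lactone 12 (not isolated)
Conditions: Pd(OAc)2 (5 mol %), PPh3 (20 mol %), HCO2H (3 equiv), Et3N (2.5 equiv), 1,4-dioxane, rt, then 90 °C
Reagents that add atoms: none
Why: Palladium-catalysed deallylation (Tsuji conditions): zerovalent palladium formed in the flask ionises the allyl ester and formate reduces the π-allyl unit to propene, giving half-acid 12, which decarboxylates on warming through the lactone enol. Reprotonation at C4 can only give the cis-fused bicycle, so C4 is set by ring strain; the benzyl ethers are inert and the phenols stay masked while the compound is heated.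

Step 7
Reactants: 13 (1R,4S,5S,8S)-8-[3,4-bis(benzyloxy)phenyl]-4-[4-(benzyloxy)-3,5-dimethoxyphenyl]-3,7-dioxabicyclo[3.3.0]octan-2-one
Product: 14 (1R,4S,5S,8S)-8-(3,4-dihydroxyphenyl)-4-(4-hydroxy-3,5-dimethoxyphenyl)-3,7-dioxabicyclo[3.3.0]octan-2-one
Conditions: H2 (1 atm), 10% Pd/C, EtOAc–THF, rt
Reagents that add atoms: none
Why: Catalytic hydrogenolysis of three aryl benzyl ethers, which cleave faster than the ring benzylic ether and lactone C–O bonds; the medium is neutral and at room temperature, so C1 and C8 have no path to epimerise.

## Compound list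

In the names of 11–14 the von Baeyer locants 1, 2, 3 and 4 fall on C4, C3, O2 and C1 of the atom labels used in the text; locants 5 to 8 are the same.

1 | 4-(benzyloxy)-3,5-dimethoxybenzaldehyde | COc1cc(C=O)cc(OC)c1OCc1ccccc1 | starting material
2 | triethyl phosphonoacetate | CCOC(=O)CP(=O)(OCC)OCC | starting material
3 | ethyl (E)-3-[4-(benzyloxy)-3,5-dimethoxyphenyl]prop-2-enoate | CCOC(=O)/C=C/c1cc(OC)c(OCc2ccccc2)c(OC)c1 | intermediate
4 | (E)-3-[4-(benzyloxy)-3,5-dimethoxyphenyl]prop-2-en-1-ol | OC/C=C/c1cc(OC)c(OCc2ccccc2)c(OC)c1 | intermediate
5 | [(2R,3R)-3-[4-(benzyloxy)-3,5-dimethoxyphenyl]oxiran-2-yl]methanol | COc1cc([C@H]2O[C@@H]2CO)cc(OC)c1OCc1ccccc1 | intermediate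
6 | 3,4-bis(benzyloxy)benzaldehyde | O=Cc1ccc(OCc2ccccc2)c(OCc2ccccc2)c1 | starting material
7 | diallyl malonate | C=CCOC(=O)CC(=O)OCC=C | starting material
8 | diallyl 2-[3,4-bis(benzyloxy)benzylidene]malonate | C=CCOC(=O)C(=Cc1ccc(OCc2ccccc2)c(OCc2ccccc2)c1)C(=O)OCC=C | intermediate
9 | diallyl 2-{[3,4-bis(benzyloxy)phenyl]({(2R,3R)-3-[4-(benzyloxy)-3,5-dimethoxyphenyl]oxiran-2-yl}methoxy)methyl}malonate (both C8 epimers, in equilibrium; not isolated, present as the malonate anion) | C=CCOC(=O)C(C(=O)OCC=C)C(OC[C@H]1O[C@@H]1c1cc(OC)c(OCc2ccccc2)c(OC)c1)c1ccc(OCc2ccccc2)c(OCc2ccccc2)c1 | intermediate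
10 | diallyl (2R,4S)-2-[3,4-bis(benzyloxy)phenyl]-4-{(S)-[4-(benzyloxy)-3,5-dimethoxyphenyl](hydroxy)methyl}oxolane-3,3-dicarboxylate (not isolated, present as the C1 alkoxide) | COc1cc([C@@H](O)[C@@H]2CO[C@H](c3ccc(OCc4ccccc4)c(OCc4ccccc4)c3)C2(C(=O)OCC=C)C(=O)OCC=C)cc(OC)c1OCc1ccccc1 | intermediate
11 | allyl (1R,4S,5S,8R)-8-[3,4-bis(benzyloxy)phenyl]-4-[4-(benzyloxy)-3,5-dimethoxyphenyl]-2-oxo-3,7-dioxabicyclo[3.3.0]octane-1-carboxylate | COc1cc([C@H]2OC(=O)[C@]3(C(=O)OCC=C)[C@H]2CO[C@@H]3c2ccc(OCc4ccccc4)c(OCc4ccccc4)c2)cc(OC)c1OCc1ccccc1 | intermediate
12 | (1R,4S,5S,8R)-8-[3,4-bis(benzyloxy)phenyl]-4-[4-(benzyloxy)-3,5-dimethoxyphenyl]-2-oxo-3,7-dioxabicyclo[3.3.0]octane-1-carboxylic acid (not isolated) | COc1cc([C@H]2OC(=O)[C@]3(C(=O)O)[C@H]2CO[C@@H]3c2ccc(OCc4ccccc4)c(OCc4ccccc4)c2)cc(OC)c1OCc1ccccc1 | intermediate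
13 | (1R,4S,5S,8S)-8-[3,4-bis(benzyloxy)phenyl]-4-[4-(benzyloxy)-3,5-dimethoxyphenyl]-3,7-dioxabicyclo[3.3.0]octan-2-one | COc1cc([C@H]2OC(=O)[C@@H]3[C@H]2CO[C@@H]3c2ccc(OCc4ccccc4)c(OCc4ccccc4)c2)cc(OC)c1OCc1ccccc1 | intermediate
14 | (1R,4S,5S,8S)-8-(3,4-dihydroxyphenyl)-4-(4-hydroxy-3,5-dimethoxyphenyl)-3,7-dioxabicyclo[3.3.0]octan-2-one | COc1cc([C@H]2OC(=O)[C@@H]3[C@H]2CO[C@@H]3c2ccc(O)c(O)c2)cc(OC)c1O | target

## Step count and risks

Total step count: 7. Longest linear sequence: 6 steps (steps 1, 2, 3, 5, 6, 7, from aldehyde 1).

**Step 5 (key step, proposed new method).**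
- What may go wrong: closure of the malonate anion onto C5 is the slow event. If it lags, the epoxy alkoxide can drain into Payne rearrangement or benzylic opening at C1. The preference between the two C8-epimeric closures rests only on a conformational argument, so facial discrimination at C8 may be poor.
- Fallback (known chemistry only; leaves the route at 1 and comes back at 13): ring A would be built first by an auxiliary-controlled anti-aldol reaction and ring B closed last by a carbenoid C–H insertion.
  - The N-succinyl imide methyl 4-[(4S)-4-benzyl-2-oxo-1,3-oxazolidin-3-yl]-4-oxobutanoate F1 (from (S)-4-benzyl-1,3-oxazolidin-2-one and methyl 4-chloro-4-oxobutanoate) would add to 1 in the MgCl2-catalysed anti-aldol reaction (MgCl2, Et3N, Me3SiCl, EtOAc).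
  - Acid methanolysis of the silyl ether would lactonise the adduct to imide lactone F2, in which the C1 aryl group is already cis to the C6 carbonyl. The (S)-auxiliary is the one expected to give this sense on the chelated-enolate model.
  - NaBH4 in wet THF would cleave the imide reductively to hydroxymethyl lactone F3.
  - Ag2O, Bu4NI and 3,4-bis(benzyloxy)benzyl chloride would give ether F4.
  - Detrifluoroacetylative diazo transfer (LiN(SiMe3)2, CF3CO2CH2CF3, then MsN3, Et3N) would give α-diazo lactone F5.
  - Rh2(OAc)4 in CH2Cl2 would close ring B by 1,5-insertion of the C4 carbenoid into the benzylic ether C–H bond at C8. This is a known entry to cis-fused 2-aryl furofuranones that places the new aryl group on the concave face, and the product is 13.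

**Step 3.**
- What may go wrong: Lewis-acid-induced opening of the electron-rich aryl epoxide at the benzylic carbon during epoxidation or work-up, with loss of material and of enantiomeric purity.
- Fallback (from 4, back at 5): the hydroxyl group would be silylated (tBuMe2SiCl, imidazole) to silyl ether F6. The alkene would be epoxidised without any Lewis acid by the Shi epoxidation (D-fructose-derived ketone, KHSO5, K2CO3 buffer, MeCN–water, 0 °C) to epoxy silyl ether F7, and Bu4NF would return 5. Trans-disubstituted styrenes are the best substrates of this method, and the D-fructose-derived ketone gives the (R,R) sense needed.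

**Step 6.**
- What may go wrong: decarboxylation may lag behind deallylation, so that prolonged heating with palladium leads to ionisation of the benzylic lactone C–O bond or to β-elimination across C4–C8.
- Fallback (from 11, back at 13): the allyl ester would be cleaved at room temperature (Pd(PPh3)4, morpholine, THF) and acid 12 isolated. It would be converted with N-hydroxypyridine-2-thione and dicyclohexylcarbodiimide into thiohydroxamate ester F8 and decarboxylated by the Barton radical chain (tBuSH, visible light, rt). Hydrogen-atom transfer to the C4 radical can only occur on the convex face, giving 13 without heat.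

**Step 7.**
- What may go wrong: hydrogenolysis of the ring benzylic C–O bonds (C1–O2, C8–O7) in competition with O-debenzylation.
- Fallback (from 13 directly to 14): non-reductive debenzylation with BCl3 and pentamethylbenzene as benzyl-cation scavenger in CH2Cl2 at −78 °C, quenched cold. No metal surface or hydrogen is involved, aryl methyl ethers survive at this temperature, and no new intermediate is formed.

## Further compounds

F1 | step 5 | methyl 4-[(4S)-4-benzyl-2-oxo-1,3-oxazolidin-3-yl]-4-oxobutanoate | COC(=O)CCC(=O)N1[C@@H](Cc2ccccc2)COC1=O
F2 | step 5 | (4S)-4-benzyl-3-{[(2S,3R)-2-[4-(benzyloxy)-3,5-dimethoxyphenyl]-5-oxooxolan-3-yl]carbonyl}-1,3-oxazolidin-2-one | O=C1C[C@@H](C(=O)N2[C@@H](Cc3ccccc3)COC2=O)[C@@H](c2cc(OC)c(OCc3ccccc3)c(OC)c2)O1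
F3 | step 5 | (4S,5S)-5-[4-(benzyloxy)-3,5-dimethoxyphenyl]-4-(hydroxymethyl)oxolan-2-one | O=C1C[C@@H](CO)[C@@H](c2cc(OC)c(OCc3ccccc3)c(OC)c2)O1
F4 | step 5 | (4S,5S)-4-({[3,4-bis(benzyloxy)phenyl]methoxy}methyl)-5-[4-(benzyloxy)-3,5-dimethoxyphenyl]oxolan-2-one | O=C1C[C@@H](COCc2ccc(OCc3ccccc3)c(OCc3ccccc3)c2)[C@@H](c2cc(OC)c(OCc3ccccc3)c(OC)c2)O1
F5 | step 5 | (4S,5S)-4-({[3,4-bis(benzyloxy)phenyl]methoxy}methyl)-5-[4-(benzyloxy)-3,5-dimethoxyphenyl]-3-diazooxolan-2-one | [N-]=[N+]=C1C(=O)O[C@H](c2cc(OC)c(OCc3ccccc3)c(OC)c2)[C@@H]1COCc1ccc(OCc2ccccc2)c(OCc2ccccc2)c1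
F6 | step 3 | tert-butyl{[(E)-3-[4-(benzyloxy)-3,5-dimethoxyphenyl]prop-2-en-1-yl]oxy}dimethylsilane | CC(C)(C)[Si](C)(C)OC/C=C/c1cc(OC)c(OCc2ccccc2)c(OC)c1
F7 | step 3 | tert-butyl{[(2R,3R)-3-[4-(benzyloxy)-3,5-dimethoxyphenyl]oxiran-2-yl]methoxy}dimethylsilane | CC(C)(C)[Si](C)(C)OC[C@H]1O[C@@H]1c1cc(OC)c(OCc2ccccc2)c(OC)c1
F8 | step 6 | 2-thioxopyridin-1(2H)-yl (1S,4S,5S,8R)-8-[3,4-bis(benzyloxy)phenyl]-4-[4-(benzyloxy)-3,5-dimethoxyphenyl]-2-oxo-3,7-dioxabicyclo[3.3.0]octane-1-carboxylate | COc1cc([C@H]2OC(=O)[C@]3(C(=O)On4ccccc4=S)[C@H]2CO[C@@H]3c2ccc(OCc4ccccc4)c(OCc4ccccc4)c2)cc(OC)c1OCc1ccccc1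
F0 | step 7 | none | none
A1 | alternative 1 | methyl (2R)-1-[3,4-bis(benzyloxy)benzoyl]-2-[4-(benzyloxy)-3,5-dimethoxybenzoyl]cyclopropane-1-carboxylate (either configuration at the quaternary carbon) | COC(=O)C1(C(=O)c2ccc(OCc3ccccc3)c(OCc3ccccc3)c2)C[C@H]1C(=O)c1cc(OC)c(OCc2ccccc2)c(OC)c1
A2 | alternative 1 | methyl (4S)-2-[3,4-bis(benzyloxy)phenyl]-4-[4-(benzyloxy)-3,5-dimethoxybenzoyl]-4,5-dihydrofuran-3-carboxylate | COC(=O)C1=C(c2ccc(OCc3ccccc3)c(OCc3ccccc3)c2)OC[C@H]1C(=O)c1cc(OC)c(OCc2ccccc2)c(OC)c1
A3 | alternative 2 | 2-[4-(benzyloxy)-3,5-dimethoxyphenyl]acetyl chloride | COc1cc(CC(=O)Cl)cc(OC)c1OCc1ccccc1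
A4 | alternative 2 | 2,5-dihydrofuran | C1=CCOC1
A5 | alternative 2 | endo-7-[4-(benzyloxy)-3,5-dimethoxyphenyl]-3-oxabicyclo[3.2.0]heptan-6-one (formed as the racemate; needed enantiomer drawn) | COc1cc([C@H]2C(=O)[C@@H]3[C@H]2COC3)cc(OC)c1OCc1ccccc1
A6 | alternative 2 | (1R,4S,5S)-4-[4-(benzyloxy)-3,5-dimethoxyphenyl]-3,7-dioxabicyclo[3.3.0]octan-2-one | COc1cc([C@H]2OC(=O)[C@@H]3[C@H]2COC3)cc(OC)c1OCc1ccccc1
A7 | alternative 3 | (4S,5S)-3-[3,4-bis(benzyloxy)benzoyl]-5-[4-(benzyloxy)-3,5-dimethoxyphenyl]-4-(hydroxymethyl)oxolan-2-one (C3 epimerisable) | COc1cc([C@H]2OC(=O)C(C(=O)c3ccc(OCc4ccccc4)c(OCc4ccccc4)c3)[C@H]2CO)cc(OC)c1OCc1ccccc1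
A8 | alternative 3 | (1R,4S,5S,8S)-8-[3,4-bis(benzyloxy)phenyl]-4-[4-(benzyloxy)-3,5-dimethoxyphenyl]-3,7-dioxabicyclo[3.3.0]octan-2-one (identical with 13) | COc1cc([C@H]2OC(=O)[C@@H]3[C@H]2CO[C@@H]3c2ccc(OCc4ccccc4)c(OCc4ccccc4)c2)cc(OC)c1OCc1ccccc1
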